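## Analysis of the target

Target 23, methyl 2-(3-bromo-12H-pyrido[1,2-a:3,4-b']diindol-13-yl)-2-oxoacetate, is a planar, fully aromatic pentacycle, and the locants of that ring system are used for its atoms throughout. Ring A (C7b, C8 to C11, C11a) and ring B (C7a, C7b, C11a, N12, C12a) make up an NH-indole, ring C (N5, C6, C7, C7a, C12a, C12b) is a pyridine-type ring fused to the indole bond C7a=C12a, ring D (N5, C12b, C13, C13a, C4a) is a pyrrole that shares N5–C12b with ring C, and ring E (C1 to C4, C4a, C13a) is the bromobenzo ring. There is no stereocentre, so all selectivity questions are constitutional: bromine at C3 (para to C13a and meta to C4a), the methoxalyl group at C13, and N5 as the bridgehead nitrogen while N12 keeps its hydrogen. The sensitive groups are the aryl bromide, which speaks against late palladium chemistry or halogen–metal exchange, the α-keto ester, which does not tolerate hydroxide or strong nucleophiles, the acidic N12–H, which can compete with N5 as a nucleophile, and the electron-rich pyrido[1,2-a]indole core as long as C13 is unsubstituted. The hard parts are to obtain ring C at the aromatic oxidation level without a dehydrogenation step and to make N5, not N12, close ring D. The plan rests on ring C: the atoms C6=C7–C7a=C12a–C12b=N5 are a 1-azatriene that the indole 2,3-bond locks s-cis, so N5–C6 can be closed by heat, and a methoxy group on N5 then leaves as the alcohol and aromatises the ring. C13 is doubly benzylic, so one 4-bromo-2-fluorobenzyl group can supply C13, ring E, the bromine and a fluoride leaving group on C4a.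

## Retrosynthetic reasoning

**Bond from C13 to the keto carbon, 23 ⇒ 19 + 20 + 21.** C13 of 19 is the enamine β-carbon of a pyrido[1,2-a]indole and its most nucleophilic position, so the side chain is removed first. In the forward sense 20 acylates C13 without a Lewis acid, and 21 turns the acid chloride 22 into the methyl ester. The keto ester is deliberately kept out of the ring D closure. If it sat on C13 beforehand, the benzylic carbon would be an enolate carbon whose oxygen lies as close to the aryl fluoride as N5 does, and closure through oxygen to a furan would compete.

**N5–C4a bond, 19 ⇒ 18 ⇒ 17.** Ring D is opened at N5–C4a. Forward, deprotonation of the C13 methylene of 17 gives an aza-enolate whose nitrogen displaces fluoride from the ortho carbon of the same benzyl group. Fluoride is the better leaving group in addition–elimination and the bromide sits meta to the reacting carbon, so the two halogens are told apart without a metal. An N12 anion could reach the same carbon through a six-membered ring, so N12 is blocked for this step. 17 therefore comes from 15 and 16, and fluoride ion takes the blocking group off 18 to give 19.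

**N5–C6 bond, 15 ⇒ 13 (key disconnection).** Ring C is opened at N5–C6 to the 1-azatriene 13. Forward, a thermal 6π closure gives 14, and loss of the N-methoxy group together with a C6 hydrogen gives the aromatic β-carboline 15. The cut is made here because it delivers ring C at the right oxidation level with heat alone. N12 stays unprotected up to this point, because a group on N12 would clash with the C13 methylene in the planar conformer that has to cyclise.

**C12b=N5 bond, 13 ⇒ 11 + 12.** The oxime ether comes from condensation of ketone 11 with 12, which brings in N5 together with its leaving group.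

**C12b–C13 bond, 11 ⇒ 8 + 10.** The ketone is cut between the carbonyl carbon and the benzylic carbon. Weinreb amide 8 takes up exactly one equivalent of the benzyl Grignard reagent 10, which is made from 9 by metal insertion into the benzylic C–Br bond.

**Indole substituents, 8 ⇒ 6 + 7, 6 ⇒ 4 + 5, 4 ⇒ 1 + 2.** The amide comes from ester 6 and 7. The vinyl group (C6 and C7) comes from Wittig methylenation of aldehyde 4 with the ylide of 5. The aldehyde comes from formylation of 1 with 2 at the only free nucleophilic position, through iminium salt 3.

## Alternatives that were turned down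

Alternative 1: Ring D is cut at N5–C12b together with the bond from C13 to the keto carbon, and ring C is left for a late acid-mediated closure of a pendant acetal onto C7a. In the forward key step PtCl2 activates a diaryl alkyne whose aniline nitrogen carries a 2,2-dimethoxyethyl chain and the methoxalyl group. The nitrogen adds to the alkyne in a 5-endo sense and the methoxalyl group shifts from nitrogen to the neighbouring carbon, which should give methyl 2-[6-bromo-1-(2,2-dimethoxyethyl)-2-(1H-indol-2-yl)-1H-indol-3-yl]-2-oxoacetate A1. What speaks for it: A1 arises in one step with ring D closed and the keto ester in the right place, and the route is convergent. What speaks against it: the migrating group is an oxalyl unit, which is more likely to be lost or decarbonylated than the simple acyl groups for which this 1,3-shift is established. The nitrogen of a tertiary oxamate is a weak nucleophile. The acetal of A1 has to survive a Lewis acidic platinum salt. The Sonogashira coupling that builds the alkyne has to distinguish an iodide from the bromide under palladium. Comparison: on convergence and on installing the side chain without a separate acylation the route through A1 is stronger. The chosen strategy offers instead reaction types that are each established on closely related substrates, and an aryl bromide that never meets a transition metal.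

Alternative 2: The NH-indole is cut at C7a–C7b, so that ring B is made last. Forward, a tricyclic ketone is condensed with an aniline that bears an ortho iodine. Pd(OAc)2 with DABCO in DMF then generates zerovalent palladium, which inserts into the carbon–iodine bond, and the enamine tautomer is arylated at C7a to give methyl 2-(3-bromo-7,12-dihydro-6H-pyrido[1,2-a:3,4-b']diindol-13-yl)acetate A2. What speaks for it: this indole annulation from a ketone is robust, arguably more predictable than a pericyclic closure at 180 °C, and it uses a cheap aniline. What speaks against it: A2 is two oxidation levels away from the target. C6–C7 must be dehydrogenated and the CH2 of the acetate must be oxidised to a ketone, both on an electron-rich skeleton. The C3–Br bond is exposed to zerovalent palladium at high temperature, and the tricyclic ketone itself costs several steps. Comparison: the route through A2 is at least as strong in the reliability of its key bond formation. The chosen strategy gives ring C aromatic directly by loss of an alcohol and installs the keto ester at the final oxidation level by one electrophilic substitution.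

Alternative 3: Ring D is cut at C13–C13a. Forward, an N-(3-bromophenyl) enaminone that already carries the keto ester is cyclised with Pd(OAc)2 and Cu(OAc)2 as reoxidant. Palladation at the enaminone α-carbon C13, C–H activation at the aryl ortho carbon para to bromine, and reductive elimination give methyl 2-(3-bromo-7,12-dihydro-6H-pyrido[1,2-a:3,4-b']diindol-13-yl)-2-oxoacetate A3. What speaks for it: the side chain is in place before the cyclisation, and only the dehydrogenation of C6–C7 separates A3 from the target. What speaks against it: the two ortho positions of the 3-bromophenyl ring differ only sterically, so the C1-bromo isomer of A3 can form. Every turnover passes through zerovalent palladium in the presence of the aryl bromide. The N-aryl enaminone precursor is itself not easy to make. The final dehydrogenation has to spare the keto ester and the bromide. Comparison: A3 is stronger in having the keto ester present early and in the number of steps after its key step. The chosen strategy offers a ring E regiochemistry that is fixed by the substitution pattern of the purchased 9 (fluorine marks C4a, bromine marks C3), no palladium, and no oxidation step.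

Key step: step 6

Assumption: oxime ether 13 is expected as an E/Z mixture and is used as such; the E isomer is drawn because it is the one that cyclises, and the isomers interconvert at the temperature of step 6.

## Route

Step 1
Reactants: 1 methyl 1H-indole-2-carboxylate; 2 N,N-dimethylformamide
Product: 4 methyl 3-formyl-1H-indole-2-carboxylate, via C3 iminium dichlorophosphate 3 (not isolated)
Conditions: POCl3 (1.5 equiv), DMF, 0 → 60 °C; then aq NaOH to pH 9, 0 °C → rt
Reagents that add atoms: N,N-dimethylformamide (2), CN(C)C=O; water, O
Why: Vilsmeier–Haack formylation; the chloroiminium ion attacks C3, the only free nucleophilic position of the 2-ester indole (hence the warming), and mild aqueous base hydrolyses iminium salt 3 to the aldehyde without touching the ester.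

Step 2
Reactants: 4 methyl 3-formyl-1H-indole-2-carboxylate; 5 methyltriphenylphosphonium bromide
Product: 6 methyl 3-ethenyl-1H-indole-2-carboxylate
Conditions: 5 (2.6 equiv), KOtBu (2.5 equiv), THF, 0 °C → rt
Reagents that add atoms: methyltriphenylphosphonium bromide (5), C[P+](c1ccccc1)(c1ccccc1)c1ccccc1.[Br-]
Why: Wittig methylenation; one equivalent of ylide is spent on the N–H and the excess converts the aldehyde into the vinyl group, while the ester is inert to a non-stabilised ylide at this temperature and the 2-acceptor keeps the 3-vinylindole from polymerising.

Step 3
Reactants: 6 methyl 3-ethenyl-1H-indole-2-carboxylate; 7 N,O-dimethylhydroxylamine hydrochloride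
Product: 8 3-ethenyl-N-methoxy-N-methyl-1H-indole-2-carboxamide
Conditions: 7 (3 equiv), iPrMgCl (7 equiv), THF, −20 → 0 °C; aq NH4Cl
Reagents that add atoms: N,O-dimethylhydroxylamine hydrochloride (7), CNOC.Cl
Why: Weinreb amide formation by aminolysis of the ester with the chloromagnesium amide made in the flask; the extra equivalent of iPrMgCl covers the indole N–H and the vinyl group is not attacked.

Step 4
Reactants: 8 3-ethenyl-N-methoxy-N-methyl-1H-indole-2-carboxamide; 9 4-bromo-2-fluorobenzyl bromide
Product: 11 2-(4-bromo-2-fluorophenyl)-1-(3-ethenyl-1H-indol-2-yl)ethan-1-one, via 4-bromo-2-fluorobenzylmagnesium bromide 10 (not isolated)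
Conditions: 9 (3 equiv), Mg turnings, Et2O, 0 °C, slow addition; then 8, THF, −20 → 0 °C; aq NH4Cl
Reagents that add atoms: 4-bromo-2-fluorobenzyl bromide (9), BrCc1ccc(Br)cc1F
Why: Magnesium inserts into the benzylic C–Br bond much faster than into the aryl C–Br bond; in the Weinreb ketone synthesis one equivalent of 10 deprotonates the N–H and the next adds once to the amide, whose N-methoxy chelate holds the tetrahedral adduct until work-up so that no tertiary alcohol forms.

Step 5
Reactants: 11 2-(4-bromo-2-fluorophenyl)-1-(3-ethenyl-1H-indol-2-yl)ethan-1-one; 12 O-methylhydroxylamine hydrochloride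
Product: 13 (1E)-2-(4-bromo-2-fluorophenyl)-1-(3-ethenyl-1H-indol-2-yl)ethan-1-one O-methyl oxime
Conditions: 12 (3 equiv), pyridine, EtOH, 70 °C
Reagents that add atoms: O-methylhydroxylamine hydrochloride (12), CON.Cl
Why: Oxime ether condensation; the 2-acylindole carbonyl is deactivated, hence the excess reagent and the heating, and the expected E/Z mixture is acceptable because the isomers equilibrate in the next step.

Step 6
Reactants: 13 (1E)-2-(4-bromo-2-fluorophenyl)-1-(3-ethenyl-1H-indol-2-yl)ethan-1-one O-methyl oxime
Product: 15 1-[(4-bromo-2-fluorophenyl)methyl]-9H-pyrido[3,4-b]indole, via N-methoxy dihydro-β-carboline 14 (not isolated)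
Conditions: o-dichlorobenzene (0.02 M, degassed), 180 °C
Reagents that add atoms: none
Why: Heating equilibrates the oxime isomers, and the E isomer, whose methoxy group points away from the vinyl terminus, can reach the planar s-cis,s-cis conformer of the 1-azatriene C6=C7–C7a=C12a–C12b=N5. A thermal disrotatory 6π-azaelectrocyclisation then joins N5 to C6 and gives 14, in which ring B is for the moment an indole-2,3-quinodimethane. Elimination of methanol across N5–C6 restores the indole, turns ring C into a pyridine without any oxidant, and makes the closure irreversible. The closest known reaction type is the thermal azaelectrocyclisation of O-alkyl oximes of 2-acyl-3-alkenylindoles and related 1-azatrienes, which gives carbolines and pyridines. Ring C closes in a pericyclic six-centre mode, and no stereocentre is formed because C6 of 14 is a CH2 group and N5 ends up planar. The step needs selectivity for the azatriene over an all-carbon triene reached by tautomerism towards C13 and over intermolecular cycloaddition of the vinylindole. The s-cis geometry enforced by the indole 2,3-bond, the unsubstituted vinyl terminus, the free N12–H, which avoids a clash with the C13 methylene in the planar conformer, and high dilution secure it. The aryl bromide, the aryl fluoride and the benzylic CH2 should be inert to heat alone.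

Step 7
Reactants: 15 1-[(4-bromo-2-fluorophenyl)methyl]-9H-pyrido[3,4-b]indole; 16 2-(trimethylsilyl)ethoxymethyl chloride
Product: 17 1-[(4-bromo-2-fluorophenyl)methyl]-9-{[2-(trimethylsilyl)ethoxy]methyl}-9H-pyrido[3,4-b]indole
Conditions: NaH (1.1 equiv), DMF, 0 °C; then 16 (1.1 equiv), 0 °C → rt
Reagents that add atoms: 2-(trimethylsilyl)ethoxymethyl chloride (16), C[Si](C)(C)CCOCCl
Why: N-alkylation of the carboline anion; the N–H is far more acidic than the benzylic CH2, so one equivalent of NaH gives only the nitrogen anion, which reacts with the α-chloro ether at N9, and the group keeps this nitrogen from displacing fluoride through a six-membered ring in step 8.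

Step 8
Reactants: 17 1-[(4-bromo-2-fluorophenyl)methyl]-9-{[2-(trimethylsilyl)ethoxy]methyl}-9H-pyrido[3,4-b]indole
Product: 18 3-bromo-12-{[2-(trimethylsilyl)ethoxy]methyl}-12H-pyrido[1,2-a:3,4-b']diindole
Conditions: KOtBu (1.2 equiv), DMSO, rt → 80 °C, argon
Reagents that add atoms: none
Why: Intramolecular nucleophilic aromatic substitution; the C13 methylene, activated by the azine and the aryl ring, is deprotonated to an aza-enolate whose nitrogen N5 adds to the ortho C–F carbon in a five-membered closure and expels fluoride, the same reaction type as the indole-forming cyclisation of metallated enamines onto unactivated ortho-fluoroarenes. Fluoride is displaced in preference to bromide because it is the better leaving group in addition–elimination and the bromine is meta to the reacting carbon, and only a slight excess of base is used so that little is left to attack ring E.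

Step 9
Reactants: 18 3-bromo-12-{[2-(trimethylsilyl)ethoxy]methyl}-12H-pyrido[1,2-a:3,4-b']diindole
Product: 19 3-bromo-12H-pyrido[1,2-a:3,4-b']diindole
Conditions: Bu4NF (5 equiv), H2NCH2CH2NH2 (5 equiv), THF, 65 °C, argon
Reagents that add atoms: none
Why: Fluoride-induced fragmentation of the N–CH2–O–CH2CH2–SiMe3 group; attack at silicon releases ethene and the hemiaminal alkoxide, which collapses to the indole-type anion and formaldehyde, and ethylenediamine captures the formaldehyde before it can react with the nucleophilic C13.

Step 10
Reactants: 19 3-bromo-12H-pyrido[1,2-a:3,4-b']diindole; 20 oxalyl chloride; 21 methanol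
Product: 23 methyl 2-(3-bromo-12H-pyrido[1,2-a:3,4-b']diindol-13-yl)-2-oxoacetate, via C13 oxoacetyl chloride 22 (not isolated)
Conditions: (COCl)2 (1.3 equiv), THF, 0 °C; then MeOH, Et3N, 0 °C → rt
Reagents that add atoms: oxalyl chloride (20), O=C(Cl)C(Cl)=O; methanol (21), CO
Why: Friedel–Crafts-type acylation without Lewis acid at C13, the enamine β-carbon of the pyrido[1,2-a]indole and the counterpart of indole C3, followed by methanolysis of the acid chloride; any lactam formed by attack of N12–H on the acid chloride is an activated N-acylindole that methanol with Et3N opens to the same ester.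

## Compound list

1 | methyl 1H-indole-2-carboxylate | COC(=O)c1cc2ccccc2[nH]1 | starting material
2 | N,N-dimethylformamide | CN(C)C=O | starting material
3 | methyl 3-[(dimethyliminio)methyl]-1H-indole-2-carboxylate dichlorophosphate | COC(=O)c1[nH]c2ccccc2c1C=[N+](C)C.[O-]P(=O)(Cl)Cl | intermediate
4 | methyl 3-formyl-1H-indole-2-carboxylate | COC(=O)c1[nH]c2ccccc2c1C=O | intermediate
5 | methyltriphenylphosphonium bromide | C[P+](c1ccccc1)(c1ccccc1)c1ccccc1.[Br-] | starting material
6 | methyl 3-ethenyl-1H-indole-2-carboxylate | COC(=O)c1[nH]c2ccccc2c1C=C | intermediate
7 | N,O-dimethylhydroxylamine hydrochloride | CNOC.Cl | starting material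
8 | 3-ethenyl-N-methoxy-N-methyl-1H-indole-2-carboxamide | CON(C)C(=O)c1[nH]c2ccccc2c1C=C | intermediate
9 | 4-bromo-2-fluorobenzyl bromide | BrCc1ccc(Br)cc1F | starting material
10 | 4-bromo-2-fluorobenzylmagnesium bromide | Br[Mg]Cc1ccc(Br)cc1F | intermediate
11 | 2-(4-bromo-2-fluorophenyl)-1-(3-ethenyl-1H-indol-2-yl)ethan-1-one | O=C(Cc1ccc(Br)cc1F)c1[nH]c2ccccc2c1C=C | intermediate
12 | O-methylhydroxylamine hydrochloride | CON.Cl | starting material
13 | (1E)-2-(4-bromo-2-fluorophenyl)-1-(3-ethenyl-1H-indol-2-yl)ethan-1-one O-methyl oxime | CO/N=C(/c1[nH]c2ccccc2c1C=C)Cc1ccc(Br)cc1F | intermediate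
14 | 1-[(4-bromo-2-fluorophenyl)methyl]-2-methoxy-3,9-dihydro-2H-pyrido[3,4-b]indole | CON1CC=C2C(Nc3ccccc23)=C1Cc1ccc(Br)cc1F | intermediate
15 | 1-[(4-bromo-2-fluorophenyl)methyl]-9H-pyrido[3,4-b]indole | Fc1cc(Br)ccc1Cc1nccc2c3ccccc3[nH]c12 | intermediate
16 | 2-(trimethylsilyl)ethoxymethyl chloride | C[Si](C)(C)CCOCCl | starting material
17 | 1-[(4-bromo-2-fluorophenyl)methyl]-9-{[2-(trimethylsilyl)ethoxy]methyl}-9H-pyrido[3,4-b]indole | Fc1cc(Br)ccc1Cc1nccc2c3ccccc3n(COCC[Si](C)(C)C)c12 | intermediate
18 | 3-bromo-12-{[2-(trimethylsilyl)ethoxy]methyl}-12H-pyrido[1,2-a:3,4-b']diindole | c1c2ccc(Br)cc2n2ccc3c4ccccc4n(COCC[Si](C)(C)C)c3c12 | intermediate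
19 | 3-bromo-12H-pyrido[1,2-a:3,4-b']diindole | c1c2ccc(Br)cc2n2ccc3c4ccccc4[nH]c3c12 | intermediate
20 | oxalyl chloride | O=C(Cl)C(Cl)=O | starting material
21 | methanol | CO | starting material
22 | 2-(3-bromo-12H-pyrido[1,2-a:3,4-b']diindol-13-yl)-2-oxoacetyl chloride | O=C(Cl)C(=O)c1c2ccc(Br)cc2n2ccc3c4ccccc4[nH]c3c12 | intermediate
23 | methyl 2-(3-bromo-12H-pyrido[1,2-a:3,4-b']diindol-13-yl)-2-oxoacetate | COC(=O)C(=O)c1c2ccc(Br)cc2n2ccc3c4ccccc4[nH]c3c12 | target

## Step count and least certain steps

Total step count: 10. Longest linear sequence: 10 steps from 1 (the Grignard reagent 10 is made within step 4).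

**Step 6 (key step).** The closure may be slow if the planar s-cis conformer or the E oxime is poorly populated. The vinylindole may oligomerise at 180 °C. Tautomerism of the oxime ether towards C13 may open an all-carbon electrocyclisation that leads to a carbazole. Fallback, from 4 back to 15: ring C is made by condensation instead of a pericyclic step. Aldehyde 4 is methoxymethylenated with (methoxymethyl)triphenylphosphonium chloride and KOtBu to methyl 3-(2-methoxyethenyl)-1H-indole-2-carboxylate F1. F1 is converted as in step 3 into the Weinreb amide N-methoxy-3-(2-methoxyethenyl)-N-methyl-1H-indole-2-carboxamide F2. Addition of 10 as in step 4 gives 2-(4-bromo-2-fluorophenyl)-1-[3-(2-methoxyethenyl)-1H-indol-2-yl]ethan-1-one F3. Heating F3 with NH4OAc in acetic acid at 100 °C unmasks the aldehyde and condenses this 1,5-dicarbonyl equivalent with ammonia to 15.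

**Step 8.** The base may deprotonate the ring E C–H between fluorine and bromine, followed by loss of bromide. The benzylic anion may be oxidised by traces of air. The addition–elimination may be slow because the arene carries no activating group. Fallback, from 15 to 23: the order is changed so that a weak base suffices. Claisen condensation of 15 with dimethyl oxalate (KOMe, 3 equiv, DMF, rt) gives methyl 3-(4-bromo-2-fluorophenyl)-2-oxo-3-(9H-pyrido[3,4-b]indol-1-yl)propanoate F4. Its stabilised anion (K2CO3, 1 equiv, DMSO, 120 °C) is cyclised through N5 with loss of fluoride to 23 directly, the free N12–H being hydrogen-bonded to the enolate oxygen and so holding that oxygen away from the aryl fluoride. Closure through oxygen remains the weak point of this variant, which is why it is not the main line.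

**Step 9.** The fragmentation may stop at the N-hydroxymethyl stage. Formaldehyde may be captured by C13 if the amine scavenger is too slow. The electron-rich product may degrade under hot basic fluoride. Fallback, from 18 to 23: C13 is acylated first with 20 and 21 as in step 10 to give methyl 2-(3-bromo-12-{[2-(trimethylsilyl)ethoxy]methyl}-12H-pyrido[1,2-a:3,4-b']diindol-13-yl)-2-oxoacetate F5. The N,O-acetal is then cleaved by acid-mediated methanolysis (HCl, MeOH, 60 °C; then K2CO3, MeOH, rt), in which the methyl ester can only be exchanged for itself, to give 23.

**Step 4.** Wurtz homocoupling may compete during the magnesium insertion, the metal may scramble into the aryl C–Br bond, and addition to the N-magnesiated amide may be incomplete. Fallback, from 8 to 11: the benzyl group is added to an aldehyde under Barbier conditions. Amide 8 is reduced with iBu2AlH (2.2 equiv, THF, −78 °C) to 3-ethenyl-1H-indole-2-carbaldehyde F6. F6 is benzylated with 9 and Zn dust in THF/aq NH4Cl at rt to racemic 2-(4-bromo-2-fluorophenyl)-1-(3-ethenyl-1H-indol-2-yl)ethan-1-ol F7. Oxidation of F7 with MnO2 in CH2Cl2 gives 11.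

**Step 2.** Deprotonation of the N–H by the ylide turns the formyl group into a vinylogous amide anion, and the olefination may stall. Fallback, from 1 to 6: the vinyl group is introduced by cross-coupling before any aryl bromide is present. Bromination of 1 with N-bromosuccinimide (DMF, 0 °C) gives methyl 3-bromo-1H-indole-2-carboxylate F8. Suzuki–Miyaura coupling of F8 with potassium vinyltrifluoroborate (Pd(dppf)Cl2, Cs2CO3, THF/H2O, 80 °C) gives 6.

## Further compounds

F1 | step 6 | methyl 3-[(E)-2-methoxyethenyl]-1H-indole-2-carboxylate (E/Z mixture expected, E drawn) | COC(=O)c1[nH]c2ccccc2c1/C=C/OC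
F2 | step 6 | N-methoxy-3-[(E)-2-methoxyethenyl]-N-methyl-1H-indole-2-carboxamide (E drawn) | CON(C)C(=O)c1[nH]c2ccccc2c1/C=C/OC
F3 | step 6 | 2-(4-bromo-2-fluorophenyl)-1-{3-[(E)-2-methoxyethenyl]-1H-indol-2-yl}ethan-1-one (E drawn) | O=C(Cc1ccc(Br)cc1F)c1[nH]c2ccccc2c1/C=C/OC
F4 | step 8 | methyl 3-(4-bromo-2-fluorophenyl)-2-oxo-3-(9H-pyrido[3,4-b]indol-1-yl)propanoate (keto tautomer drawn, configurationally labile) | COC(=O)C(=O)C(c1ccc(Br)cc1F)c1nccc2c3ccccc3[nH]c12
F5 | step 9 | methyl 2-(3-bromo-12-{[2-(trimethylsilyl)ethoxy]methyl}-12H-pyrido[1,2-a:3,4-b']diindol-13-yl)-2-oxoacetate | COC(=O)C(=O)c1c2ccc(Br)cc2n2ccc3c4ccccc4n(COCC[Si](C)(C)C)c3c12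
F6 | step 4 | 3-ethenyl-1H-indole-2-carbaldehyde | O=Cc1[nH]c2ccccc2c1C=C
F7 | step 4 | rac-2-(4-bromo-2-fluorophenyl)-1-(3-ethenyl-1H-indol-2-yl)ethan-1-ol | OC(Cc1ccc(Br)cc1F)c1[nH]c2ccccc2c1C=C
F8 | step 2 | methyl 3-bromo-1H-indole-2-carboxylate | COC(=O)c1[nH]c2ccccc2c1Br
A1 | alternative 1 | methyl 2-[6-bromo-1-(2,2-dimethoxyethyl)-2-(1H-indol-2-yl)-1H-indol-3-yl]-2-oxoacetate | COC(=O)C(=O)c1c2ccc(Br)cc2n(CC(OC)OC)c1-c1cc2ccccc2[nH]1
A2 | alternative 2 | methyl 2-(3-bromo-7,12-dihydro-6H-pyrido[1,2-a:3,4-b']diindol-13-yl)acetate | COC(=O)Cc1c2ccc(Br)cc2n2CCc3c4ccccc4[nH]c3c12
A3 | alternative 3 | methyl 2-(3-bromo-7,12-dihydro-6H-pyrido[1,2-a:3,4-b']diindol-13-yl)-2-oxoacetate | COC(=O)C(=O)c1c2ccc(Br)cc2n2CCc3c4ccccc4[nH]c3c12
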